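A small charge of L, 1.1 mM, stands against 2.50 mM of Q in the flask.

| setting | winter | noon | dawn | flask |
|---|---|---|---|---|
| D | 0.10 M | 0.10 M | 0.10 M | 0.10 M |
| X | 1.1 equiv | 1.1 equiv | 1.1 equiv | 1.10 equiv |
| Q | 3.5 mol% | 5.5 mol% | 2.5 mol% | 2.5 mol% |
| J | 0.2 mol% | 0.2 mol% | 0.4 mol% | 0.2 mol% |
| L | 1.1 mM | 1.1 mM | 1.1 mM | 1.1 mM |
| remark | run made earlier | run made earlier | run made earlier |  |

| run | time / s | G / % | D / % |
|---|---|---|---|
| winter | 12.0 | 0.9 | 77.7 |
| winter | 25.0 | 2.3 | 62.2 |
| winter | 40.0 | 4.5 | 48.1 |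
| winter | 50.0 | 6.6 | 41.3 |
| winter | 60.0 | 9.6 | 32.6 |
| winter | 80.0 | 15.1 | 24.3 |
| winter | 90.0 | 16.7 | 20.2 |
| noon | 10.0 | 0 | 70.5 |
| noon | 12.0 | 1.2 | 66.4 |
| noon | 15.0 | 1.7 | 60.2 |
| noon | 25.0 | 3.7 | 44.2 |
| noon | 40.0 | 8.0 | 27.5 |
| noon | 60.0 | 13.4 | 14.7 |
| noon | 90.0 | 22.3 | 6.2 |
| dawn | 10.0 | 0.1 | 85.6 |
| dawn | 15.0 | 1.6 | 80.2 |
| dawn | 25.0 | 3.9 | 71.6 |
| dawn | 50.0 | 9.7 | 55.3 |
| dawn | 90.0 | 22.6 | 37.8 |

(each reading ± 0.5 percentage points)

- "the catalyst" is Q with its forms; J is a second catalyst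
- no earlier run changes the charge of X; that part of a forecast is a guess

- apparent order in X when 50% of the D are converted (percent change of the rate of making G for one percent more X charged)
- apparent order in Q when 50% of the D are converted (percent change of the rate of making G for one percent more Q charged)

We fold the two into one number:

λ = 0.440

This is the poison ratio, the share of charged Q that L removes. Free Q is then the charge less L, so one percent more Q gives g percent more free Q:

g = 1.79

Test it on D. From 25.0 s to 90.0 s, noon loses D faster than winter by a log ratio of 1.75. The charges of Q stand at 1.57 and the free Q at 1.83, so the reading lies nearer free Q.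

But λ is not enough for G. We call E the charge found neither as D nor as G, and we take G to grow from it. We need a second number, w = G/E at 50% conversion. Dawn reads about 13.6% G there. We take half of that for the flask's J, which gives:

w = 0.157

More free Q reaches that conversion sooner, with less G and so more E. More X, if X acts in the step to G (a guess), makes more G and leaves less E. Our reckoning is:

order in Q ≈ g·w = 0.281

order in X ≈ 1 − w = 0.843

The forecast differs: 0.23 (0.12 to 0.35) for Q and 0.6 (0 to 1.1) for X, with the sag of D read “as if L (1.1 mM) removes about 1 mM of Q”.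

The flask gives 0.36 for Q and 0.85 for X.

    D + Q → Q + E (k = 7.10 M⁻¹ s⁻¹)
    X + J + E → J + G (k = 210 M⁻² s⁻¹)
    Q + L → Z (k = 45.0 M⁻¹ s⁻¹)

In the flask after 2.50 min, L stands at 0% of its charge and Z holds 44.0% of the catalyst, against λ of 0.440. The simulated flask without the path from Q + L to Z shows what this does to the order. The flask's order in Q, 0.36, is 2.66 times the 0.13 of that run, more than g of 1.79.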